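**Assumption:** the target (albaspidin iBiB type) has no stereocentre and is achiral, so no enantioselective step is needed; the enol tautomer drawn in the SMILES is taken as the target.

## Retrosynthetic overview

1. Target 12 is cut at its four C–CH3 bonds: both cyclohexadienone rings are traced back to benzene rings, giving the fully aromatic diarylmethane 7 and four equivalents of iodomethane 8.
2. Diarylmethane 7 is cut at the CH2 bridge into two molecules of the symmetric phlorisobutyrophenone 3 and formaldehyde 4.
3. Ketone 3 comes from phloroglucinol 1 and isobutyryl chloride 2 by C-acylation.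
4. No ring is built: both carbocycles are the benzene ring of phloroglucinol, joined first and then dearomatised together in the last step.

## Route

**Step 1**
Reactants: 1 phloroglucinol (benzene-1,3,5-triol); 2 isobutyryl chloride
Product: 3 phlorisobutyrophenone [2-methyl-1-(2,4,6-trihydroxyphenyl)propan-1-one]
Conditions: AlCl3 (3.5 equiv), PhNO2/CH2Cl2, 0 °C to 60 °C, 3 h; then ice/aq. HCl
Reagents that add atoms: isobutyryl chloride (2), CC(C)C(Cl)=O
Why: Friedel–Crafts C-acylation of the very electron-rich triol stops at the mono-ketone because the chelated acyl group deactivates the ring; no stereocentre is formed.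

**Step 2**
Reactants: 3 phlorisobutyrophenone (two molecules, used in excess); 4 formaldehyde
Product: 7 bis(3-isobutyryl-2,4,6-trihydroxyphenyl)methane, via hydroxymethyl adduct 5 (not isolated), via ortho-quinone methide 6 (not isolated)
Conditions: 37% aq. CH2O (0.25 equiv per 3), 1% aq. NaOH (1 equiv per 3), 0 °C to rt, 15 min; then 1 M HCl; unreacted 3 recovered
Reagents that add atoms: formaldehyde (4), C=O
Why: Phenolate hydroxymethylation (Lederer–Manasse type) at one of the two equivalent free ring carbons, loss of hydroxide to the ortho-quinone methide and Michael capture by a second phloroglucinolate give the diarylmethane, with the large excess of 3 suppressing trimer formation; no stereocentre is formed.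

**Step 3 (key step)**
Reactants: 7 bis(3-isobutyryl-2,4,6-trihydroxyphenyl)methane; 8 iodomethane (4.2 equiv)
Product: 12 2,2'-methylenebis[3,5-dihydroxy-4,4-dimethyl-6-(2-methylpropanoyl)cyclohexa-2,5-dien-1-one] (target), via monomethyl intermediate 9 (not isolated), via bis-C-methyl intermediate 10 (not isolated), via trimethyl monodienone intermediate 11 (not isolated)
Conditions: NaOMe (6.2 equiv), MeI (4.2 equiv), MeOH, 0 °C to rt, 24 h; then 1 M HCl
Reagents that add atoms: iodomethane (8), CI
Why: Proposed new method: in NaOMe/MeOH each phloroglucinolate ring of 7 is C-methylated by SN2 at its only unsubstituted ring carbon and then a second time at the same carbon rather than at the electronically equivalent but much more hindered bridge-bearing carbon, so both rings lose aromaticity in one flask and end as acyl-stabilised enolised β-triketones, the closest known reaction being the NaOMe/MeI dearomative gem-dimethylation of monomeric acylphloroglucinols to acylfilicinic acids; no stereocentre is formed.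

## Compound list

1 | phloroglucinol (benzene-1,3,5-triol) | Oc1cc(O)cc(O)c1 | starting material
2 | isobutyryl chloride (2-methylpropanoyl chloride) | CC(C)C(Cl)=O | starting material
3 | phlorisobutyrophenone, 2-methyl-1-(2,4,6-trihydroxyphenyl)propan-1-one | CC(C)C(=O)c1c(O)cc(O)cc1O | intermediate
4 | formaldehyde (37% aqueous) | C=O | starting material
5 | hydroxymethyl adduct, 1-[2,4,6-trihydroxy-3-(hydroxymethyl)phenyl]-2-methylpropan-1-one | CC(C)C(=O)c1c(O)cc(O)c(CO)c1O | intermediate (not isolated)
6 | ortho-quinone methide, 3,5-dihydroxy-6-methylidene-2-(2-methylpropanoyl)cyclohexa-2,4-dien-1-one | CC(C)C(=O)C1=C(O)C=C(O)C(=C)C1=O | intermediate (not isolated)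
7 | bis(3-isobutyryl-2,4,6-trihydroxyphenyl)methane | CC(C)C(=O)c1c(O)cc(O)c(Cc2c(O)cc(O)c(C(=O)C(C)C)c2O)c1O | intermediate
8 | iodomethane | CI | starting material
9 | monomethyl intermediate: 7 carrying one C-methyl at the free ring carbon of one ring | CC(C)C(=O)c1c(O)c(C)c(O)c(Cc2c(O)cc(O)c(C(=O)C(C)C)c2O)c1O | intermediate (not isolated)
10 | bis-C-methyl intermediate, bis(3-isobutyryl-5-methyl-2,4,6-trihydroxyphenyl)methane | CC(C)C(=O)c1c(O)c(C)c(O)c(Cc2c(O)c(C)c(O)c(C(=O)C(C)C)c2O)c1O | intermediate (not isolated)
11 | trimethyl monodienone intermediate: one ring already the gem-dimethyl dienone, the other still the 5-methyl arene | CC(C)C(=O)C1=C(O)C(C)(C)C(O)=C(Cc2c(O)c(C)c(O)c(C(=O)C(C)C)c2O)C1=O | intermediate (not isolated)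
12 | 2,2'-methylenebis[3,5-dihydroxy-4,4-dimethyl-6-(2-methylpropanoyl)cyclohexa-2,5-dien-1-one], achiral | CC(C)C(=O)C1=C(O)C(C)(C)C(O)=C(CC2=C(O)C(C)(C)C(O)=C(C(=O)C(C)C)C2=O)C1=O | target

## Step count and risks

Total steps: 3. Longest linear sequence: 3 (phloroglucinol 1 to target 12).

**Most likely to fail, in order of risk:**

**Step 3 (fourfold C-methylation with double dearomatisation).** The risks are methylation at the bridge-bearing ring carbon, over-methylation of the product triketone enolate, some O-methylation, and base-induced scission of the CH2 bridge. Fallback: the dearomatisation is moved to the monomer. Setting out from 3, treatment with NaOMe (3 equiv) and MeI (2.2 equiv) in MeOH gives isobutyrylfilicinic acid F3, whose ring has only one nucleophilic carbon left. Formalin (0.5 equiv) in 1% aq. NaOH at room temperature then converts F3 through the hydroxymethyl adduct F4 and the methylidene trione F5, which is captured by a second molecule of F3 in a Michael addition. Acidification returns the route at target 12.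

**Step 2 (methylene bridging of a nucleophile with two free positions).** Compound 7 still has one free carbon per ring, so trimers and higher oligomers compete. Fallback: the one-carbon unit is installed on one molecule first as an isolable amine. Setting out from 3, aqueous Me2NH (1 equiv) and formalin (1 equiv) in EtOH at 0 °C give the Mannich base 1-[3-(dimethylaminomethyl)-2,4,6-trihydroxyphenyl]-2-methylpropan-1-one F2. Heating F2 with 3 (3 equiv) in dioxane at 90 °C expels dimethylamine, releases the ortho-quinone methide 6 slowly in the presence of excess nucleophile, and comes back to the route at 7.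

**Step 1 (Friedel–Crafts acylation).** O-acylation and diacylation can lower the yield. Fallback: a Houben–Hoesch reaction instead of an acyl chloride. Setting out from 1, isobutyronitrile with ZnCl2 and dry HCl in Et2O at 0 °C precipitates the ketiminium salt 2-methyl-1-(2,4,6-trihydroxyphenyl)propan-1-iminium chloride F1, which cannot react a second time. Hydrolysis of F1 in boiling water comes back to the route at 3.

## Further compounds

F1 | step 1 | 2-methyl-1-(2,4,6-trihydroxyphenyl)propan-1-iminium chloride | CC(C)C(=[NH2+])c1c(O)cc(O)cc1O.[Cl-]
F2 | step 2 | 1-[3-(dimethylaminomethyl)-2,4,6-trihydroxyphenyl]-2-methylpropan-1-one | CC(C)C(=O)c1c(O)cc(O)c(CN(C)C)c1O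
F3 | step 3 | isobutyrylfilicinic acid, 3,5-dihydroxy-4,4-dimethyl-2-(2-methylpropanoyl)cyclohexa-2,5-dien-1-one | CC(C)C(=O)C1=C(O)C(C)(C)C(O)=CC1=O
F4 | step 3 | hydroxymethyl adduct, 3,5-dihydroxy-2-(hydroxymethyl)-4,4-dimethyl-6-(2-methylpropanoyl)cyclohexa-2,5-dien-1-one | CC(C)C(=O)C1=C(O)C(C)(C)C(O)=C(CO)C1=O
F5 | step 3 | methylidene trione, 5-hydroxy-6,6-dimethyl-2-methylidene-4-(2-methylpropanoyl)cyclohex-4-ene-1,3-dione | CC(C)C(=O)C1=C(O)C(C)(C)C(=O)C(=C)C1=O
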